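The dissolution coefficient of 0.046 s⁻¹ meets, in this flask, a draw on dissolved G by X of 0.0450 s⁻¹.

    X + G → Z + Q (k1 = 3.0 M⁻¹ s⁻¹)
    X + G → D + Q (k2 = 1.5 M⁻¹ s⁻¹)
    G + Z → L + Q (k3 = 0.075 M⁻¹ s⁻¹)
    G + D → L + Q (k4 = 0.52 M⁻¹ s⁻¹)
    J ⇌ G, rate k5*(cs5 - [G]) while solid is left; crystals form when [G] > cs5 (cs5 = 3.3 mM, k5 = 0.046 s⁻¹)
    X + Q → X.Q (k6 = 0.85 M⁻¹ s⁻¹)

X 10 mM; J 10.0 mM; time 1.0 min

- given per volume of solution although it is solid: J
- at the start none of J is in solution
- run time (flask): 1.0 min

- epsilon: doubling the solubility in step 5, all else as stated
- zeta: doubling the dissolution coefficient of step 5, all else as stated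

* the Z standing at 1.0 min, as a percentage of the X charged
* the change that raises the amount of Z at 1.0 min, in percent of the X charged most ("none" if none brings more than 2 percentage points) (epsilon / zeta / none)
* amount of Z at 1.0 min, in percent of the X charged, after epsilon

In this flask G comes from the solid J, closing on saturation in a dissolving time of 21.7 s, and goes with X into Z and D, each G lasting, at the charged X, a using time of 22.2 s. These two times are the pair to hold. The step that forms X.Q takes X and Q but leaves G alone, and the two steps to L start with no Z or D and carry smaller constants than the steps from X. The quotient of the pair is 0.978, the draw ratio, dissolving time over using time. While solid is left, X stands at its charge and the steps to L are set aside, inflow balances outflow at the solubility divided by one plus this ratio. A ratio of one is the symmetric case, half of saturation. This flask lies close to it, at 1.67 mM, which is half of 3.3 mM. By my reckoning, doubling the solubility doubles that level to 3.34 mM, while doubling the coefficient halves the ratio and gives less than that, 2.22 mM. The reckoning stops there and picks epsilon.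

The forecast gives 21% for y, epsilon as best and 36% for yb, on this ground: “Doubling the solubility nearly doubles the driving force for dissolution”.

The simulation gives 21.0%, epsilon with 15 percentage points against 6.6 points for zeta, and 35.7%.

In the flask at 1.00 min, with X read at 63.4%, the draw ratio is 0.620 and the level 2.04 mM; [G] reads 1.91 mM, and G, each step taken net, is still made 1.14 times faster than it is used up. With X charged at 2.5 mM in the neighbour and read at 57.8% of that charge, the ratio becomes 0.141 and the level 2.89 mM, and [G] in that neighbour reads 2.70 mM at 1.00 min. The flask is not at rest at 1.00 min: X stands at 63.4% and solid J at 48.9% of its charge. At 10.0 min the flask holds X at 0.0711%, J at 0%, [G] at 1.02 mM, L at 12.2%, X.Q at 22.3% and Z at 48.6%.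

All constants were chosen freely; what happens was integrated by code.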